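**Plan**

1. The last bonds made are cut first: the 2H-pyran ring is opened at both C4–C4a and O1–C2, which removes a C5 unit (3-methylbut-2-enal) and leaves the chromene-free, methylene-bridged dimer.
2. Enabling feature: in that dimer the benzene-ring carbon C5 is the only unsubstituted ring carbon of either six-membered ring and lies between the phenolic oxygens O4 and O6. Condensation with the enal there gives the ortho-quinone methide O6=C6–C5=CH–CH=CMe2, a 1-oxatriene that closes to the pyran ring by oxa-6π electrocyclisation (formal [3+3]).
3. Next cut: the CH2 bridge, giving hexanoylphloroglucinol (from phloroglucinol and hexanoyl chloride), a one-carbon iminium salt and the acetylcyclohexanetrione that carries the stereocentre.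
4. The trione ring is cut at C2–C3 (Claisen ring closure) and C6–C1 (acetoacetylation of a methyl ketone enolate with diketene), back to an α-geranyl-α-methyl acetoacetate.
5. Forward order: stereocentre, trione ring, acylated benzene ring, CH2 bridge, pyran ring last; no protecting groups.
6. Stereochemistry: the single quaternary centre is set by alkylating the D-valine tert-butyl ester enamine of ethyl 2-methylacetoacetate with geranyl bromide, which also supplies the E olefin. The centre has no α-hydrogen, and its two ring arms are distinguished by construction (the ester carbon ends next to C–acetyl, the ketone carbon next to C–CH2).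

Key step: step 6

Assumption (sense of induction in step 2): under the toluene/HMPA protocol the lithio-enamine of the D-valine auxiliary is taken to be alkylated on the face that gives the R keto ester; if the sense proves opposite, the THF protocol or L-valine tert-butyl ester gives the same compound with no change to the route.

Remark: β-triketones are drawn in one enol form, and the R descriptors refer to the form drawn.

**Route**

Step 1
Reactants: 1 ethyl 2-methyl-3-oxobutanoate; 2 D-valine tert-butyl ester
Product: 3 tert-butyl (2R)-2-{[(2Z)-4-ethoxy-3-methyl-4-oxobut-2-en-2-yl]amino}-3-methylbutanoate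
Conditions: cat. BF3·OEt2, benzene, reflux, Dean–Stark
Reagents that add atoms: none
Why: Acid-catalysed condensation of a β-keto ester with a primary amine under azeotropic removal of water should give the conjugated, N–H···O=C chelated (Z)-enamino ester; this loads the auxiliary, creates no stereocentre and leaves the valine centre untouched.

Step 2
Reactants: 3 enamino ester; 4 geranyl bromide
Product: 6 ethyl (2R,4E)-2-acetyl-2,5,9-trimethyldeca-4,8-dienoate, via ketimine 5 (not isolated)
Conditions: LDA (1.2 equiv), toluene, −78 °C; HMPA (3 equiv); 4, −78 → −55 °C; then 10% aq. citric acid, rt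
Reagents that add atoms: water, O
Why: Auxiliary-controlled asymmetric alkylation of the chiral enamine of an α-alkyl β-keto ester: LDA removes the N–H to give a lithio-enamine in which lithium is chelated by nitrogen and the valine tert-butyl ester carbonyl, the isopropyl group and the ligand sphere of lithium leave one face of the α-carbon open, SN2 attack on the primary allylic bromide (E geometry retained) sets the quaternary centre as R, and mild aqueous acid hydrolyses ketimine 5 and returns the auxiliary.

Step 3
Reactants: 6 keto ester; 7 diketene
Product: 9 (4R)-2-acetyl-4-[(2E)-3,7-dimethylocta-2,6-dien-1-yl]-3,5-dihydroxy-4-methylcyclohexa-2,5-dien-1-one, via triketo ester 8 (not isolated)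
Conditions: LDA (1.05 equiv), THF, −78 °C; 7, −78 → −20 °C; then t-BuOK (2.2 equiv), 0 °C → rt; 1 M HCl
Reagents that add atoms: none
Why: The ketone can be deprotonated only at its methyl group (the other α-carbon is quaternary), so the kinetic lithium enolate should be acetoacetylated at carbon by ring opening of diketene at its acyl carbon, and under tert-butoxide the doubly stabilised carbanion between the 5- and 7-carbonyl groups of 8 attacks the ester in a six-membered Claisen (Dieckmann-type) ring closure driven by deprotonation of the acidic product; the quaternary centre has no α-hydrogen, and because the ester carbon ends next to the acetyl-bearing carbon and the former ketone carbon next to the ring CH, the configuration of 6 is carried over without any achiral intermediate.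

Step 4
Reactants: 10 phloroglucinol; 11 hexanoyl chloride
Product: 12 1-(2,4,6-trihydroxyphenyl)hexan-1-one
Conditions: AlCl3 (4 equiv), PhNO2/CH2Cl2, 0 → 45 °C; ice/aq. HCl
Reagents that add atoms: none
Why: Friedel–Crafts C-acylation of the symmetrical, electron-rich triphenol; the three ring positions are equivalent and the first acyl group deactivates the ring, so monoacylation is expected and no stereocentre is involved.

Step 5
Reactants: 9 acetyl trione; 13 N,N-dimethylmethyleneiminium iodide (Eschenmoser's salt); 12 hexanoylphloroglucinol
Product: 15 (4R)-2-acetyl-4-[(2E)-3,7-dimethylocta-2,6-dien-1-yl]-6-[(3-hexanoyl-2,4,6-trihydroxyphenyl)methyl]-3,5-dihydroxy-4-methylcyclohexa-2,5-dien-1-one, via Mannich salt 14 (not isolated)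
Conditions: 13 (1.05 equiv), MeCN, 0 °C → rt; then 12 (3 equiv), 60 °C
Reagents that add atoms: none
Why: Mannich aminomethylation of the only enolic C–H of 9 (C6, between two enolised carbonyl carbons), then thermal loss of dimethylamine hydroiodide to the 6-methylene trione, an ortho-quinone-methide-type acceptor that is captured at carbon (Michael/Friedel–Crafts alkylation) by one of the two equivalent ring positions of 12; all of 9 is converted into 14 before the acceptor is released, which excludes its homodimer, the excess of 12 suppresses double alkylation, and the stereocentre is not involved.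

Step 6
Reactants: 15 chromene-free dimer; 16 3-methylbut-2-enal (prenal)
Product: 18 (4R)-2-acetyl-4-[(2E)-3,7-dimethylocta-2,6-dien-1-yl]-6-[(8-hexanoyl-5,7-dihydroxy-2,2-dimethyl-2H-chromen-6-yl)methyl]-3,5-dihydroxy-4-methylcyclohexa-2,5-dien-1-one, via ortho-quinone methide 17 (not isolated)
Conditions: 16 (1.5 equiv), ethylenediammonium diacetate (20 mol%), toluene, 90 °C, Ar, dark
Reagents that add atoms: none
Why: The ammonium acetate turns prenal into its iminium ion, which is attacked by C5 of the hexanoylphloroglucinol ring of 15 (ortho to O4–H and O6–H), and loss of the amine gives ortho-quinone methide 17, the 1-oxatriene O6=C6–C5=CH–CH=CMe2, so the aryl–CH bond is made by a Knoevenagel-type condensation. A thermally allowed disrotatory oxa-6π electrocyclisation of 17 then joins O6 to the CMe2 terminus and restores the benzene ring; the closest known reaction type is the amine-catalysed formal [3+3] chromenylation of acylphloroglucinols and other 1,3-dioxygenated arenes with α,β-unsaturated aldehydes. The 2H-pyran ring is thus closed by a pericyclic 6π ring closure and not by an ionic exo or endo cyclisation. No stereocentre is formed (C2 of the chromene carries two methyl groups) and the quaternary centre of the trione ring, which has no α-hydrogen, is not touched. Site selectivity is secured by the substitution pattern: every other nucleophilic ring carbon of both six-membered rings is already substituted, so only one C–C bond can form and a second annulation is impossible. The selectivity that has to be won is the direction of closure (O6, ortho to the hexanoyl group, and not O4): O4–H lies between the bridge and the new vinyl group and should be held as hydrogen-bond donor to a trione oxygen across the CH2 bridge while O2–H chelates the hexanoyl carbonyl, which leaves O6 as the quinonoid oxygen of 17, the sense of closure expected from the behaviour of 3-alkylated acylphloroglucinols.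

**Compound list**

1 | ethyl 2-methyl-3-oxobutanoate | CCOC(=O)C(C)C(C)=O | starting material
2 | D-valine tert-butyl ester | CC(C)[C@@H](N)C(=O)OC(C)(C)C | starting material
3 | tert-butyl (2R)-2-{[(2Z)-4-ethoxy-3-methyl-4-oxobut-2-en-2-yl]amino}-3-methylbutanoate | CCOC(=O)/C(C)=C(/C)N[C@H](C(C)C)C(=O)OC(C)(C)C | intermediate
4 | geranyl bromide, (2E)-1-bromo-3,7-dimethylocta-2,6-diene | BrC/C=C(\C)CCC=C(C)C | starting material
5 | tert-butyl (2R)-2-{[(3R,5E)-3-(ethoxycarbonyl)-3,6,10-trimethylundeca-5,9-dien-2-ylidene]amino}-3-methylbutanoate (ketimine) | CCOC(=O)[C@](C)(C/C=C(\C)CCC=C(C)C)C(C)=N[C@H](C(C)C)C(=O)OC(C)(C)C | intermediate (not isolated)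
6 | ethyl (2R,4E)-2-acetyl-2,5,9-trimethyldeca-4,8-dienoate | CCOC(=O)[C@](C)(C/C=C(\C)CCC=C(C)C)C(C)=O | intermediate
7 | diketene (4-methylideneoxetan-2-one) | C=C1CC(=O)O1 | starting material
8 | ethyl (2R)-2-[(2E)-3,7-dimethylocta-2,6-dien-1-yl]-2-methyl-3,5,7-trioxooctanoate | CCOC(=O)[C@](C)(C/C=C(\C)CCC=C(C)C)C(=O)CC(=O)CC(C)=O | intermediate (not isolated)
9 | (4R)-2-acetyl-4-[(2E)-3,7-dimethylocta-2,6-dien-1-yl]-3,5-dihydroxy-4-methylcyclohexa-2,5-dien-1-one | CC(=O)C1=C(O)[C@](C)(C/C=C(\C)CCC=C(C)C)C(O)=CC1=O | intermediate
10 | phloroglucinol (benzene-1,3,5-triol) | Oc1cc(O)cc(O)c1 | starting material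
11 | hexanoyl chloride | CCCCCC(=O)Cl | starting material
12 | 1-(2,4,6-trihydroxyphenyl)hexan-1-one | CCCCCC(=O)c1c(O)cc(O)cc1O | intermediate
13 | N,N-dimethylmethyleneiminium iodide (Eschenmoser's salt) | C=[N+](C)C.[I-] | starting material
14 | (4R)-2-acetyl-6-[(dimethylammonio)methyl]-4-[(2E)-3,7-dimethylocta-2,6-dien-1-yl]-3,5-dihydroxy-4-methylcyclohexa-2,5-dien-1-one iodide (Mannich salt) | CC(=O)C1=C(O)[C@](C)(C/C=C(\C)CCC=C(C)C)C(O)=C(C[NH+](C)C)C1=O.[I-] | intermediate (not isolated)
15 | (4R)-2-acetyl-4-[(2E)-3,7-dimethylocta-2,6-dien-1-yl]-6-[(3-hexanoyl-2,4,6-trihydroxyphenyl)methyl]-3,5-dihydroxy-4-methylcyclohexa-2,5-dien-1-one | CCCCCC(=O)c1c(O)c(CC2=C(O)[C@@](C)(C/C=C(\C)CCC=C(C)C)C(O)=C(C(C)=O)C2=O)c(O)cc1O | intermediate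
16 | 3-methylbut-2-enal (prenal) | CC(C)=CC=O | starting material
17 | ortho-quinone methide of 15: the former benzene carbon C5 carries a (Z)-3-methylbut-2-en-1-ylidene group, C6 is the quinonoid C=O, O2–H and O4–H are enolic, the trione ring (4R) is unchanged | CCCCCC(=O)C1=C(O)C(CC2=C(O)[C@@](C)(C/C=C(\C)CCC=C(C)C)C(O)=C(C(C)=O)C2=O)=C(O)/C(=C/C=C(C)C)C1=O | intermediate (not isolated)
18 | (4R)-2-acetyl-4-[(2E)-3,7-dimethylocta-2,6-dien-1-yl]-6-[(8-hexanoyl-5,7-dihydroxy-2,2-dimethyl-2H-chromen-6-yl)methyl]-3,5-dihydroxy-4-methylcyclohexa-2,5-dien-1-one (CNP0319887.1) | CCCCCC(=O)c1c(O)c(CC2=C(O)[C@@](C)(C/C=C(\C)CCC=C(C)C)C(O)=C(C(C)=O)C2=O)c(O)c2c1OC(C)(C)C=C2 | target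

**Count and risks**

Total step count: 6. Longest linear sequence: 5 steps (1, 2, 3, 5, 6); step 4 is a one-step branch.

Steps most likely to fail:

1. Step 6. The pyran ring may close through the wrong phenol oxygen (O4 instead of O6), and under heat and amine the methylene bridge may open by a retro-Michael process and redistribute the two halves. The fallback sets out from 12 and comes back at 18; it replaces steps 5 and 6 and uses 9 directly. The para hydroxyl of 12 is masked first (MOMCl, i-Pr2NEt, CH2Cl2, 0 °C) to give 1-[2,6-dihydroxy-4-(methoxymethoxy)phenyl]hexan-1-one F1. Annulation of this symmetrical phenol with 16 (ethylenediammonium diacetate, toluene, 90 °C) can close only through an ortho oxygen and should give 1-[7-hydroxy-5-(methoxymethoxy)-2,2-dimethyl-2H-chromen-8-yl]hexan-1-one F2. The helper group is then removed (HCl, MeOH, 40 °C) to give 1-(5,7-dihydroxy-2,2-dimethyl-2H-chromen-8-yl)hexan-1-one F3. A Mannich reaction at its only free ring carbon (aq. CH2O, Me2NH, EtOH, rt) should give 1-{6-[(dimethylamino)methyl]-5,7-dihydroxy-2,2-dimethyl-2H-chromen-8-yl}hexan-1-one F4, which is heated with 9 (MeCN, 60–80 °C) so that the bridge is formed last and under mild conditions, arriving at 18.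

2. Step 3. Diketene may be attacked at oxygen or oligomerise, and proton transfer from the first-formed triketone may quench unreacted enolate before acylation is complete. The fallback sets out from 6 and comes back at 8. The acetoacetyl unit is introduced in masked form by a crossed Claisen condensation of 6 with ethyl (2-methyl-1,3-dioxolan-2-yl)acetate (NaH, THF, reflux; only the methyl ketone of 6 can enolise toward the ester) to give ethyl (2R)-2-[(2E)-3,7-dimethylocta-2,6-dien-1-yl]-2-methyl-6-(2-methyl-1,3-dioxolan-2-yl)-3,5-dioxohexanoate F5. The ketal is then removed (PPTS, aq. acetone, 40 °C) to give 8, which is cyclised with t-BuOK as in the second stage of step 3.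

3. Step 5. The methylene trione may be released before aminomethylation is complete and be captured by remaining 9, or 12 may be alkylated twice. The fallback sets out from 12 and comes back at 15, with the roles of the partners reversed. An excess of 12 is aminomethylated once (aq. CH2O, Me2NH, EtOH, 0 °C) to give the stable phenolic Mannich base 1-{3-[(dimethylamino)methyl]-2,4,6-trihydroxyphenyl}hexan-1-one F6. Heating F6 with 9 (dioxane, 80 °C) generates the aromatic ortho-quinone methide in the presence of the single-site trione nucleophile and should give 15.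

Further compounds
F1 | step 6 | 1-[2,6-dihydroxy-4-(methoxymethoxy)phenyl]hexan-1-one | CCCCCC(=O)c1c(O)cc(OCOC)cc1O
F2 | step 6 | 1-[7-hydroxy-5-(methoxymethoxy)-2,2-dimethyl-2H-chromen-8-yl]hexan-1-one | CCCCCC(=O)c1c(O)cc(OCOC)c2c1OC(C)(C)C=C2
F3 | step 6 | 1-(5,7-dihydroxy-2,2-dimethyl-2H-chromen-8-yl)hexan-1-one | CCCCCC(=O)c1c(O)cc(O)c2c1OC(C)(C)C=C2
F4 | step 6 | 1-{6-[(dimethylamino)methyl]-5,7-dihydroxy-2,2-dimethyl-2H-chromen-8-yl}hexan-1-one | CCCCCC(=O)c1c(O)c(CN(C)C)c(O)c2c1OC(C)(C)C=C2
F5 | step 3 | ethyl (2R)-2-[(2E)-3,7-dimethylocta-2,6-dien-1-yl]-2-methyl-6-(2-methyl-1,3-dioxolan-2-yl)-3,5-dioxohexanoate | CCOC(=O)[C@](C)(C/C=C(\C)CCC=C(C)C)C(=O)CC(=O)CC1(C)OCCO1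
F6 | step 5 | 1-{3-[(dimethylamino)methyl]-2,4,6-trihydroxyphenyl}hexan-1-one | CCCCCC(=O)c1c(O)cc(O)c(CN(C)C)c1O
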